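**Retrosynthetic overview**
1. Target 14 ⇐ tris-MOM ether 13 by acetal cleavage.
2. 13 ⇐ racemic isoflavanone 10 by forming the C3–O bond: catalytic enantioselective aerobic α-hydroxylation, which sets the only stereocentre (proposed new step).
3. 10 ⇐ chromanone 7 + aryl bromide 9 by Pd α-arylation (C3–C1′).
4. 7 ⇐ 7-hydroxychroman-4-one 1 by 6,8-diiodination, MOM protection and twofold Suzuki prenylation; 9 ⇐ 4-bromoresorcinol 8.
5. Rings: none is built; the chromanone bicycle (A/C) and the B ring are bought intact, joined at C3–C1′, then oxidised at C3.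

Assumption: 7-hydroxychroman-4-one (1) is taken as an inexpensive catalogue compound; every compound that delivers atoms to a product carries a number, other reagents are named in the conditions only.

The target is the (3R) enantiomer; CIP order at C3 is OH > C4(=O) > C2H2 > aryl, and it is unchanged by MOM protection.

**Step 1**
Reactants: 1 7-hydroxychroman-4-one; 2 N-iodosuccinimide
Product: 3 7-hydroxy-6,8-diiodochroman-4-one
Conditions: NIS (2.2 equiv), TFA (0.2 equiv), MeCN, 0 °C → rt
Reagents that add atoms: N-iodosuccinimide (2), O=C1CCC(=O)N1I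
Why: Electrophilic aromatic iodination; C6 and C8 are each ortho/para to two oxygen donors (7-OH and O1), so both are iodinated before C5 or the ketone α-position reacts.

**Step 2**
Reactants: 3 7-hydroxy-6,8-diiodochroman-4-one; 4 chloromethyl methyl ether
Product: 5 6,8-diiodo-7-(methoxymethoxy)chroman-4-one
Conditions: MOMCl (1.5 equiv), K2CO3 (2 equiv), acetone, rt
Reagents that add atoms: chloromethyl methyl ether (4), COCCl
Why: Williamson-type O-alkylation; the acidic di-ortho-iodophenoxide forms with carbonate and the very reactive MOMCl alkylates it despite the flanking iodines, leaving the ketone untouched.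

**Step 3**
Reactants: 5 6,8-diiodo-7-(methoxymethoxy)chroman-4-one; 6 prenylboronic acid pinacol ester
Product: 7 7-(methoxymethoxy)-6,8-bis(3-methylbut-2-en-1-yl)chroman-4-one
Conditions: prenylBpin (3 equiv), Pd(dppf)Cl2·CH2Cl2 (10 mol %), K3PO4 (4 equiv), THF–H2O 10:1, 70 °C
Reagents that add atoms: prenylboronic acid pinacol ester (6), CC(C)=CCB1OC(C)(C)C(C)(C)O1
Why: Twofold Suzuki–Miyaura coupling; the prenyl–Pd species equilibrates through the π-allyl form and reductively eliminates from the less hindered primary terminus, giving the linear prenyl group at C6 and C8.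

**Step 4**
Reactants: 8 4-bromoresorcinol; 4 chloromethyl methyl ether
Product: 9 1-bromo-2,4-bis(methoxymethoxy)benzene
Conditions: MOMCl (2.5 equiv), K2CO3 (4 equiv), acetone, 0 °C → rt
Reagents that add atoms: chloromethyl methyl ether (4), COCCl
Why: Twofold Williamson-type O-alkylation of both phenols; the aryl bromide is inert.

**Step 5**
Reactants: 7 7-(methoxymethoxy)-6,8-bis(3-methylbut-2-en-1-yl)chroman-4-one; 9 1-bromo-2,4-bis(methoxymethoxy)benzene
Product: 10 (±)-3-[2,4-bis(methoxymethoxy)phenyl]-7-(methoxymethoxy)-6,8-bis(3-methylbut-2-en-1-yl)chroman-4-one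
Conditions: Pd(OAc)2 (5 mol %), t-Bu3P·HBF4 (10 mol %), NaOt-Bu (2.2 equiv), toluene, 70 °C; then aq NH4Cl
Reagents that add atoms: none
Why: Pd-catalysed ketone α-arylation (Buchwald–Hartwig type) at C3, the only enolisable position; the ortho-substituted aryl group blocks a second arylation, and C3 is formed racemic, which does not matter because step 6 passes through the planar enolate.

**Step 6**
Reactants: 10 (±)-3-[2,4-bis(methoxymethoxy)phenyl]-7-(methoxymethoxy)-6,8-bis(3-methylbut-2-en-1-yl)chroman-4-one; 11 dioxygen
Product: 13 (3R)-3-[2,4-bis(methoxymethoxy)phenyl]-3-hydroxy-7-(methoxymethoxy)-6,8-bis(3-methylbut-2-en-1-yl)chroman-4-one, via tris-MOM (3R)-3-hydroperoxyisoflavanone 12 (not isolated)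
Conditions: O2 (1 atm), N-(9-anthracenylmethyl)cinchonidinium or -cinchoninium chloride (10 mol %; pseudoenantiomer chosen to give the (R)-alcohol), 50% aq KOH, P(OEt)3 (2 equiv), toluene, 0 °C
Reagents that add atoms: dioxygen (11), O=O
Why: Proposed new method: chiral phase-transfer-catalysed enantioselective aerobic α-hydroxylation of an isoflavanone (C3–H → C3–OH), not yet shown for 3-aryl-chroman-4-one enolates; interfacial KOH removes the doubly activated C3–H, the planar enolate enters toluene as a tight ion pair with the cinchona ammonium ion, whose anthracenyl and quinoline walls and C9–OH hydrogen bond shield one face, triplet O2 adds to the open face by electron transfer and radical recombination to give hydroperoxide 12, and P(OEt)3 reduces the O–O bond at once so that C3–C4 cleavage cannot compete, while O2 and the enolate leave the prenyl olefins alone; the sense of induction cannot be predicted with confidence, so it is checked on first use (ECD, chiral HPLC); the closest known reaction types are phase-transfer aerobic α-hydroxylation of 2-substituted indanones and tetralones and phase-transfer α-alkylation of isoflavanone enolates.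

**Step 7**
Reactants: 13 (3R)-3-[2,4-bis(methoxymethoxy)phenyl]-3-hydroxy-7-(methoxymethoxy)-6,8-bis(3-methylbut-2-en-1-yl)chroman-4-one
Product: 14 (3R)-3-(2,4-dihydroxyphenyl)-3,7-dihydroxy-6,8-bis(3-methylbut-2-en-1-yl)chroman-4-one
Conditions: HCl (1.25 M in MeOH), 0 → 35 °C
Reagents that add atoms: none
Why: Acid-catalysed transacetalisation of the three aryl MOM ethers to dimethoxymethane; the quaternary C3 has no α-hydrogen and cannot epimerise, and dilute anhydrous acid at or below 35 °C is expected to stay below the threshold for prenyl–phenol chroman closure or ionisation of the α-keto tertiary alcohol.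

**Compound list**
1 | 7-hydroxychroman-4-one | O=C1CCOc2cc(O)ccc12 | starting material
2 | N-iodosuccinimide | O=C1CCC(=O)N1I | starting material
3 | 7-hydroxy-6,8-diiodochroman-4-one | O=C1CCOc2c(I)c(O)c(I)cc12 | intermediate
4 | chloromethyl methyl ether | COCCl | starting material
5 | 6,8-diiodo-7-(methoxymethoxy)chroman-4-one | COCOc1c(I)cc2c(c1I)OCCC2=O | intermediate
6 | prenylboronic acid pinacol ester | CC(C)=CCB1OC(C)(C)C(C)(C)O1 | starting material
7 | 7-(methoxymethoxy)-6,8-bis(3-methylbut-2-en-1-yl)chroman-4-one | CC(C)=CCc1cc2c(c(CC=C(C)C)c1OCOC)OCCC2=O | intermediate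
8 | 4-bromoresorcinol | Oc1ccc(Br)c(O)c1 | starting material
9 | 1-bromo-2,4-bis(methoxymethoxy)benzene | COCOc1ccc(Br)c(OCOC)c1 | intermediate
10 | (±)-3-[2,4-bis(methoxymethoxy)phenyl]-7-(methoxymethoxy)-6,8-bis(3-methylbut-2-en-1-yl)chroman-4-one | CC(C)=CCc1cc2c(c(CC=C(C)C)c1OCOC)OCC(c1ccc(OCOC)cc1OCOC)C2=O | intermediate
11 | dioxygen | O=O | starting material
12 | (3R)-3-[2,4-bis(methoxymethoxy)phenyl]-3-hydroperoxy-7-(methoxymethoxy)-6,8-bis(3-methylbut-2-en-1-yl)chroman-4-one | CC(C)=CCc1cc2c(c(CC=C(C)C)c1OCOC)OC[C@](OO)(c1ccc(OCOC)cc1OCOC)C2=O | intermediate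
13 | (3R)-3-[2,4-bis(methoxymethoxy)phenyl]-3-hydroxy-7-(methoxymethoxy)-6,8-bis(3-methylbut-2-en-1-yl)chroman-4-one | CC(C)=CCc1cc2c(c(CC=C(C)C)c1OCOC)OC[C@](O)(c1ccc(OCOC)cc1OCOC)C2=O | intermediate
14 | (3R)-3-(2,4-dihydroxyphenyl)-3,7-dihydroxy-6,8-bis(3-methylbut-2-en-1-yl)chroman-4-one | CC(C)=CCc1cc2c(c(CC=C(C)C)c1O)OC[C@](O)(c1ccc(O)cc1O)C2=O | target

**Total step count:** 7. **Longest linear sequence:** 6 (steps 1, 2, 3, 5, 6, 7).

**Steps most likely to fail**

Step 6 (proposed new hydroxylation): the ion pair may give low ee with the twisted 2′-alkoxyaryl enolate, or the hydroperoxide may fragment. The fallback sets out from 10 and comes back at 13. Compound 10 is converted into its potassium enolate (KHMDS, THF, −78 °C) and oxidised with an enantiopure (8,8-dichlorocamphorylsulfonyl)oxaziridine, using the antipode that gives the (R)-alcohol. This is the established reagent-controlled asymmetric enolate hydroxylation, known for 2-substituted tetralone- and chromanone-type enolates, and the N-sulfonyloxaziridine does not epoxidise prenyl groups at −78 °C. New compound on the way: none F0.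

Step 3 (twofold prenylation): linear versus reverse-prenyl selectivity and coupling at the doubly flanked C8 iodide are uncertain. The fallback sets out from 5 and comes back at 7. A twofold Suzuki coupling with allylboronic acid pinacol ester, which has no regiochemical ambiguity, gives 6,8-diallyl-7-(methoxymethoxy)chroman-4-one F1. Twofold olefin cross-metathesis with 2-methyl-2-butene (Grubbs second-generation catalyst, CH2Cl2, 40 °C) then converts both allyl groups into prenyl groups.

Step 5 (α-arylation): the electron-rich, ortho-substituted bromide may couple slowly, and the alkali enolate of the chromanone may ring-open by β-elimination of the phenoxide. The fallback sets out from 7 and comes back at 10. The enolate is taken out of the basic medium: TMSOTf/Et3N (CH2Cl2, 0 °C) gives 7-(methoxymethoxy)-6,8-bis(3-methylbut-2-en-1-yl)-4-(trimethylsilyloxy)-2H-chromene F2. F2 is arylated with 9 under base-free conditions (Pd2(dba)3, P(t-Bu)3, Bu3SnF, CsF, toluene, 85 °C), that is, fluoride/tin-mediated transmetalation of a preformed silyl enol ether in place of an alkali enolate.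

**Further compounds**
F1 | step 3 | 6,8-diallyl-7-(methoxymethoxy)chroman-4-one | C=CCc1cc2c(c(CC=C)c1OCOC)OCCC2=O
F2 | step 5 | 7-(methoxymethoxy)-6,8-bis(3-methylbut-2-en-1-yl)-4-(trimethylsilyloxy)-2H-chromene | CC(C)=CCc1cc2c(c(CC=C(C)C)c1OCOC)OCC=C2O[Si](C)(C)C
F0 | step 6 | none | none
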